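(The earlier runs and the new flask were computed from invented constants; noise was put on by code.)

You have two questions: how much product each flask holds at 4.0 h, and how those percentages run from the first flask to the last.

all flasks: free catalyst 0.72 mM
- delta: substrate 0.027 M; solid reagent 0.13 M; run made earlier
- gamma: substrate 0.24 M; solid reagent 0.13 M; run made earlier
- Monday's: substrate 0.050 M; solid reagent 0.130 M; time 4.0 h
- Saturday's: substrate 0.10 M; solid reagent 0.130 M; time 4.0 h
- Sunday's: substrate 0.20 M; solid reagent 0.130 M; time 4.0 h
- Wednesday's: substrate 0.40 M; solid reagent 0.130 M; time 4.0 h

| run | time / h | product / % |
|---|---|---|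
| delta | 0.250 | 30 |
| delta | 0.333 | 38 |
| delta | 0.667 | 50 |
| delta | 1.00 | 57 |
| delta | 1.50 | 66 |
| delta | 3.00 | 81 |
| gamma | 0.200 | 2 |
| gamma | 0.500 | 0 |
| gamma | 1.00 | 4 |
| gamma | 1.50 | 8 |
| gamma | 2.00 | 7 |
| gamma | 3.00 | 7 |

(each reading ± 2 percentage points)

- as a solid, counted per litre of solution: solid reagent
- at the start none of the solid reagent is in solution
- "hardly changes" means that all values lie within two and a half points (for a concentration: within two and a half percent of the largest)

- amount of product at the end, in percent of the substrate charged for Monday's, Saturday's, Sunday's, Wednesday's, in this order
- the course of these numbers from the first flask to the last (rises all the way / rises, then falls / falls all the way / falls, then rises / hardly changes)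

Turn the second question round. For the percentage to hold steady, product concentration has to grow in step with the substrate charge. At 3.00 h the delta run reads 81%, and on the gamma charge that percentage would be 0.194 M. The last gamma readings, 8%, 7% and 7%, average to 0.0176 M of product. Call this S, the stall amount: the product concentration at which a run's readings go flat. So gamma stands far from proportion.

Compare rates. Up to 1.50 h, the delta readings average 0.0119 M/h. Gamma, at about S by 1.50 h, averages about the same, 0.0117 M/h, though gamma was charged with more substrate. Then the comparison drifts. Delta slows to 0.00270 M/h over its last stretch, and gamma goes flat. Gamma's stall is no limiting reagent running out, since S is less than the solid reagent charged.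

My reckoning: each flask reaches about S, so its percentage is S divided by its substrate charge. That gives 35.2%, 17.6%, 8.80% and 4.40%, falling all the way. Expect Monday's to land above its figure, because delta already held 0.0219 M at 3.00 h, more than S.

The forecast gives 54%, 23%, 9% and 3.5%, and the shape falls all the way. Its ground: “The amount of product looks capped at around 0.02 M, and the cap falls slowly as substrate increases.” Its Monday's figure is higher than mine, and its Wednesday's is lower.

The flasks give 39.4%, 17.3%, 8.09% and 3.90%, and the course falls all the way.

    2 catalyst intermediate B → spent catalyst (k = 1000 /M/min)
    partner + catalyst intermediate A → catalyst intermediate B (k = 7200 /M/min)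
    catalyst intermediate B → free catalyst + product (k = 4.90 /min)
    solid reagent ⇌ partner, rate k4*(cs4 - [partner]) while solid is left; crystals form when [partner] > cs4 (solubility = 0.0660 M, k = 0.130 /min)
    substrate + free catalyst → catalyst intermediate A (k = 190 /M/min)

In Saturday's flask at 4.00 h, spent catalyst stands at 99.5% of the catalyst charged, while 82% of the substrate is still there. Now divide S by the charge of Wednesday's flask: you get 4.40%, and Wednesday's flask holds 3.90%.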